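**Plan**
- Numbering: furan ring carbons C1–C4, then the chain from the furan-bound CH2 (C5) through the ketones C10 and C18 to the isopropyl CH (C20); E-alkenes at C7=C8 and C15=C16.
- Enabling feature: the only stereocentre, C12, carries a methyl group, lies β to the C10 ketone and sits between C11H2 and C13H2. It is therefore the β-carbon of an E-propenyl ketone that accepts the C13 chain as a nucleophile. The furan is the only ring and is bought intact.
- Retrosynthesis: cut C17–C18 and C18–C19 (allyl benzoate + CO + isobutylzinc), then C12–C13 (asymmetric conjugate addition). On the left cut C9–C10 (allylbarium + crotonaldehyde) and C5–C6 (furylmethyl Grignard + isoprene monoxide); on the right cut C14–C15 and C16–CH3 (carboalumination/alkenyl coupling).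
- Forward: the C1–C12 enone is made in five steps from furan-3-ylmethanol and the C13–C17 silyloxy diene in two steps from prop-2-yn-1-ol. They are joined by one-pot hydrozirconation and copper-catalysed conjugate addition, and desilylation, benzoylation and carbonylative coupling then add C18–C21. No ring is formed at any stage.
- Stereochemistry: C12 (S) comes from the chiral copper–phosphoramidite catalyst. E-C7=C8 comes from the anti-SN2′ opening of the vinyl oxirane, and E-C15=C16 from syn methylalumination followed by stereoretentive coupling.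

Key step: step 8

Assumption: with the phosphoramidite L built from (S)-BINOL and bis[(S)-1-phenylethyl]amine, the alkyl group is taken to arrive on the enone face that gives 12S; should the adduct prove to be 12R, the mirror-image ligand is used with no other change.
Notation: in SMILES the η5-C5H5 rings of zirconocene species are written as σ-bonded cyclopentadienyl groups.

**Step 1**
Reactants: 1 furan-3-ylmethanol
Product: 3 3-(chloromethyl)furan, via furan-3-ylmethyl methanesulfonate 2 (not isolated)
Conditions: MsCl, 2,4,6-collidine, LiCl, DMF, 0 °C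
Reagents that add atoms: lithium chloride, [Li+].[Cl-]; methanesulfonyl chloride, CS(=O)(=O)Cl (second chloride source)
Why: The alcohol is mesylated and the furylmethyl mesylate is displaced in the same flask by chloride (SN2 halide exchange under collidine buffer), which avoids the strong acid that would polymerise the furan.

**Step 2**
Reactants: 3 3-(chloromethyl)furan; 4 2-methyl-2-vinyloxirane (racemic isoprene monoxide)
Product: 6 (E)-5-(furan-3-yl)-2-methylpent-2-en-1-ol, via (furan-3-ylmethyl)magnesium chloride 5 (not isolated)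
Conditions: Mg, THF, 0 °C → rt; then 4, CuBr·SMe2 (10 mol %), THF, −30 °C; aq NH4Cl
Reagents that add atoms: none
Why: The benzylic-type chloride inserts Mg normally and, with catalytic monovalent copper, the Grignard reagent opens the vinyl oxirane by anti-SN2′ attack at the terminal vinyl carbon (copper-catalysed allylic substitution), forming C5–C6 and a 2-methylalk-2-en-1-ol that should be predominantly E because the oxirane reacts through its s-trans conformer; any Z isomer is removed by chromatography (AgNO3-doped silica if needed).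

**Step 3**
Reactants: 6 (E)-5-(furan-3-yl)-2-methylpent-2-en-1-ol
Product: 8 3-[(E)-5-chloro-4-methylpent-3-en-1-yl]furan, via allylic methanesulfonate 7 (not isolated)
Conditions: MsCl, 2,4,6-collidine, LiCl, DMF, 0 °C
Reagents that add atoms: lithium chloride, [Li+].[Cl-]; methanesulfonyl chloride, CS(=O)(=O)Cl (second chloride source)
Why: The same in situ mesylate/chloride exchange applies; SN2 displacement at the primary allylic carbon should proceed without allylic transposition and without loss of the E geometry.

**Step 4**
Reactants: 8 3-[(E)-5-chloro-4-methylpent-3-en-1-yl]furan; 9 (E)-but-2-enal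
Product: 11 racemic (2E,6E)-9-(furan-3-yl)-6-methylnona-2,6-dien-4-ol, via allylbarium chloride 10 (not isolated)
Conditions: BaI2, Li, biphenyl, THF, rt (activated barium); 8, −78 °C; then 9, −78 °C; aq NH4Cl
Reagents that add atoms: none
Why: Allylbarium reagents formed from allylic chlorides and zerovalent activated barium at −78 °C hold their geometry and add to aldehydes through the α-carbon (C9) and to enals in a 1,2 sense (Barbier-type allylmetal addition), which gives the unbranched dienol with C9–C10 formed instead of the branched γ-adduct expected from zinc, indium or chromium reagents.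

**Step 5**
Reactants: 11 (2E,6E)-9-(furan-3-yl)-6-methylnona-2,6-dien-4-ol
Product: 12 (2E,6E)-9-(furan-3-yl)-6-methylnona-2,6-dien-4-one
Conditions: Dess–Martin periodinane, NaHCO3, CH2Cl2, 0 °C → rt
Reagents that add atoms: none
Why: Dess–Martin oxidation under bicarbonate buffer converts the allylic/homoallylic carbinol into the ketone at neutral pH, so the C7=C8 alkene should stay out of conjugation and the C11=C12 enone should keep its E geometry; the enone is used promptly.

**Step 6**
Reactants: 13 prop-2-yn-1-ol
Product: 14 tert-butyldimethyl(prop-2-yn-1-yloxy)silane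
Conditions: TBSCl, imidazole, CH2Cl2, 0 °C → rt
Reagents that add atoms: tert-butyldimethylsilyl chloride, CC(C)(C)[Si](C)(C)Cl
Why: Imidazole-assisted silylation of the primary alcohol removes the hydroxyl proton that Me3Al and Cp2Zr(H)Cl would otherwise consume.

**Step 7**
Reactants: 14 tert-butyldimethyl(prop-2-yn-1-yloxy)silane; 15 bromoethene
Product: 17 (E)-tert-butyldimethyl[(2-methylpenta-2,4-dien-1-yl)oxy]silane, via alkenyldimethylalane 16 (not isolated)
Conditions: Me3Al, Cp2ZrCl2 (25 mol %), CH2Cl2, 0 °C → rt; volatiles removed; then 15, Pd(PPh3)4 (5 mol %), ZnCl2 (cat.), THF, rt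
Reagents that add atoms: trimethylaluminium, C[Al](C)C
Why: Zirconium-catalysed Negishi carboalumination adds CH3 and Al syn across the terminal alkyne with aluminium on the terminal carbon, and the alkenylalane then undergoes stereoretentive palladium-catalysed Negishi-type coupling with bromoethene (C14–C15), which fixes the E geometry of C15=C16.

**Step 8**
Reactants: 17 (E)-tert-butyldimethyl[(2-methylpenta-2,4-dien-1-yl)oxy]silane; 12 (2E,6E)-9-(furan-3-yl)-6-methylnona-2,6-dien-4-one
Product: 20 (3E,8S,11E)-13-[(tert-butyldimethylsilyl)oxy]-1-(furan-3-yl)-4,8,12-trimethyltrideca-3,11-dien-6-one, via alkylzirconocene chloride 18 (not isolated), via zirconium enolate 19 (not isolated)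
Conditions: 17 (2.5 equiv), Cp2Zr(H)Cl (2.0 equiv), CH2Cl2, rt; then CuCl (10 mol %), L (10 mol %), AgOTf (AgOSO2CF3, 11 mol %), 12 (1.0 equiv), Et2O, rt; aq NH4Cl
Reagents that add atoms: none
Why: Cp2Zr(H)Cl adds syn across the less hindered terminal C13=C14 bond of the diene with zirconium on C13 and leaves the trisubstituted C15=C16 alkene and its E geometry untouched; the alkyl group then passes to the cationic monovalent copper–phosphoramidite complex generated from CuCl and AgOTf, the alkylcopper π-binds C11=C12 of the s-cis enone, adds at C12 and reductively eliminates to form C12–C13, and the zirconium enolate 19 is protonated at C11 on work-up. The closest known reaction type is the copper-catalysed asymmetric conjugate addition of alkylzirconocenes from alkene hydrozirconation to enones, which has been extended to acyclic enones. No ring is closed; the step joins two achiral acyclic halves of similar size. The new C12 stereocentre is controlled by the chiral phosphoramidite on copper, which selects one enantiotopic face of the E-propenyl ketone, the ligand enantiomer being chosen for 12S. The step needs 1,4- over 1,2-addition, survival of the doubly activated C9H2 between the ketone and C7=C8, and no carbonyl reduction: the soft alkylcopper and the non-basic alkylzirconocene secure the first two, the excess of diene over Cp2Zr(H)Cl secures the third, and the geometric purity of the enone (from E-crotonaldehyde) supports the face selectivity.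

**Step 9**
Reactants: 20 (3E,8S,11E)-13-[(tert-butyldimethylsilyl)oxy]-1-(furan-3-yl)-4,8,12-trimethyltrideca-3,11-dien-6-one
Product: 21 (3E,8S,11E)-1-(furan-3-yl)-13-hydroxy-4,8,12-trimethyltrideca-3,11-dien-6-one
Conditions: Bu4NF, AcOH, THF, 0 °C → rt
Reagents that add atoms: none
Why: Fluoride cleaves the primary allylic silyl ether (Si–O cleavage driven by the Si–F bond), the AcOH buffer keeps the medium from isomerising the C7=C8 β,γ-alkene, and C12 cannot epimerise because it is not α to the carbonyl.

**Step 10**
Reactants: 21 (3E,8S,11E)-1-(furan-3-yl)-13-hydroxy-4,8,12-trimethyltrideca-3,11-dien-6-one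
Product: 22 (2E,6S,10E)-13-(furan-3-yl)-2,6,10-trimethyl-8-oxotrideca-2,10-dien-1-yl benzoate
Conditions: BzCl, pyridine, DMAP (cat.), CH2Cl2, 0 °C
Reagents that add atoms: benzoyl chloride, O=C(Cl)c1ccccc1
Why: DMAP-catalysed acylation of the primary allylic alcohol gives the benzoate, a leaving group suited to ionisation by zerovalent palladium.

**Step 11**
Reactants: 22 (2E,6S,10E)-13-(furan-3-yl)-2,6,10-trimethyl-8-oxotrideca-2,10-dien-1-yl benzoate
Product: 23 idiadione, (6E,10S,14E)-17-(furan-3-yl)-2,6,10,14-tetramethylheptadeca-6,14-diene-4,12-dione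
Conditions: CO (1 atm), iBuZnBr (2 equiv), Pd(PPh3)4 (5 mol %), THF–HMPA, rt
Reagents that add atoms: carbon monoxide, [C-]#[O+]; isobutylzinc bromide, CC(C)C[Zn]Br
Why: In this carbonylative three-component Negishi-type coupling, zerovalent palladium ionises the allylic benzoate to a π-allyl complex, CO inserts at the unhindered terminus C17 to give an acylpalladium species, and transmetalation from the alkylzinc followed by reductive elimination forms C18–C19; this is a known route from allylic benzoates, CO and alkylzinc halides to β,γ-unsaturated ketones, and the non-basic organozinc leaves the C10 ketone and C12 untouched.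

**Compound list**
1 | furan-3-ylmethanol | OCc1ccoc1 | starting material
2 | furan-3-ylmethyl methanesulfonate (not isolated) | CS(=O)(=O)OCc1ccoc1 | intermediate
3 | 3-(chloromethyl)furan | ClCc1ccoc1 | intermediate
4 | 2-methyl-2-vinyloxirane (racemic) | C=CC1(C)CO1 | starting material
5 | (furan-3-ylmethyl)magnesium chloride (not isolated) | Cl[Mg]Cc1ccoc1 | intermediate
6 | (E)-5-(furan-3-yl)-2-methylpent-2-en-1-ol | OC/C(C)=C/CCc1ccoc1 | intermediate
7 | (E)-5-(furan-3-yl)-2-methylpent-2-en-1-yl methanesulfonate (not isolated) | CS(=O)(=O)OC/C(C)=C/CCc1ccoc1 | intermediate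
8 | 3-[(E)-5-chloro-4-methylpent-3-en-1-yl]furan | ClC/C(C)=C/CCc1ccoc1 | intermediate
9 | (E)-but-2-enal | C/C=C/C=O | starting material
10 | [(E)-5-(furan-3-yl)-2-methylpent-2-en-1-yl]barium chloride (not isolated) | Cl[Ba]C/C(C)=C/CCc1ccoc1 | intermediate
11 | (2E,6E)-9-(furan-3-yl)-6-methylnona-2,6-dien-4-ol (racemic) | C/C=C/C(O)C/C(C)=C/CCc1ccoc1 | intermediate
12 | (2E,6E)-9-(furan-3-yl)-6-methylnona-2,6-dien-4-one | C/C=C/C(=O)C/C(C)=C/CCc1ccoc1 | intermediate
13 | prop-2-yn-1-ol | C#CCO | starting material
14 | tert-butyldimethyl(prop-2-yn-1-yloxy)silane | C#CCO[Si](C)(C)C(C)(C)C | intermediate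
15 | bromoethene | C=CBr | starting material
16 | [(E)-3-(tert-butyldimethylsilyloxy)-2-methylprop-1-en-1-yl]dimethylalumane (not isolated) | C/C(=C\[Al](C)C)CO[Si](C)(C)C(C)(C)C | intermediate
17 | (E)-tert-butyldimethyl[(2-methylpenta-2,4-dien-1-yl)oxy]silane | C=C/C=C(\C)CO[Si](C)(C)C(C)(C)C | intermediate
18 | chlorobis(cyclopentadienyl)[(E)-5-(tert-butyldimethylsilyloxy)-4-methylpent-3-en-1-yl]zirconium (not isolated) | CC(C)(C)[Si](C)(C)OC/C(C)=C/CC[Zr](Cl)(C1C=CC=C1)C1C=CC=C1 | intermediate
19 | chlorobis(cyclopentadienyl)zirconium enolate (O-bound at C10, C10=C11) of 20 (not isolated; enolate geometry not defined) | CC(C)(C)[Si](C)(C)OC/C(C)=C/CC[C@H](C)C=C(O[Zr](Cl)(C1C=CC=C1)C1C=CC=C1)C/C(C)=C/CCc1ccoc1 | intermediate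
20 | (3E,8S,11E)-13-[(tert-butyldimethylsilyl)oxy]-1-(furan-3-yl)-4,8,12-trimethyltrideca-3,11-dien-6-one | CC(C)(C)[Si](C)(C)OC/C(C)=C/CC[C@H](C)CC(=O)C/C(C)=C/CCc1ccoc1 | intermediate
21 | (3E,8S,11E)-1-(furan-3-yl)-13-hydroxy-4,8,12-trimethyltrideca-3,11-dien-6-one | OC/C(C)=C/CC[C@H](C)CC(=O)C/C(C)=C/CCc1ccoc1 | intermediate
22 | (2E,6S,10E)-13-(furan-3-yl)-2,6,10-trimethyl-8-oxotrideca-2,10-dien-1-yl benzoate | O=C(OC/C(C)=C/CC[C@H](C)CC(=O)C/C(C)=C/CCc1ccoc1)c1ccccc1 | intermediate
23 | idiadione, (6E,10S,14E)-17-(furan-3-yl)-2,6,10,14-tetramethylheptadeca-6,14-diene-4,12-dione | C/C(=C\CC[C@H](C)CC(=O)C/C(C)=C/CCc1ccoc1)CC(=O)CC(C)C | target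

**Step count**
Total: 11 steps. Longest linear sequence: 9 steps (steps 1–5 and 8–11).

**Steps most likely to fail**

Step 8. The transfer of the alkyl group to the acyclic aliphatic enone may be sluggish, the copper–phosphoramidite complex may discriminate the enone faces poorly, or unconsumed Zr–H may reduce the carbonyl. The fallback sets the stereocentre on a thioester acceptor and forms C9–C10 afterwards; it sets out from 17 (with 8 for the last C–C bond) and comes back at 20. Diene 17 is hydrozirconated as in step 8 to 18, which N-bromosuccinimide cleaves to {[(E)-5-bromo-2-methylpent-2-en-1-yl]oxy}(tert-butyl)dimethylsilane F1. Mg in THF converts it into [(E)-5-(tert-butyldimethylsilyloxy)-4-methylpent-3-en-1-yl]magnesium bromide F2. This is added to S-ethyl (E)-but-2-enethioate (C/C=C/C(=O)SCC) with CuBr·SMe2 and the appropriate enantiomer of Tol-BINAP in tBuOMe at −70 °C, a well-established enantioselective Grignard conjugate addition, to give S-ethyl (3S,6E)-8-[(tert-butyldimethylsilyl)oxy]-3,7-dimethyloct-6-enethioate F3. Reduction with iBu2AlH at −78 °C gives (3S,6E)-8-[(tert-butyldimethylsilyl)oxy]-3,7-dimethyloct-6-enal F4. Allylbarium 10, made from 8 as in step 4, adds to it to give (3E,8S,11E)-13-[(tert-butyldimethylsilyl)oxy]-1-(furan-3-yl)-4,8,12-trimethyltrideca-3,11-dien-6-ol F5 as a mixture of carbinol epimers, and buffered Dess–Martin oxidation returns the route to 20.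

Step 11. The allyl and alkyl groups may couple directly without CO uptake, the π-allyl intermediate may isomerise with loss of the E geometry or react at C15, and the new C15=C16 alkene may migrate into conjugation with the C18 carbonyl. The fallback brings C18–C21 in at the alcohol oxidation level before the fragment union; it sets out from 12 and comes back at 23. 3-Methylbutanal and 3-bromoprop-1-yne with Zn (THF, aq NH4Cl, Barbier conditions) give 6-methylhept-1-yn-4-ol F6, and TBSCl/imidazole gives tert-butyldimethyl[(6-methylhept-1-yn-4-yl)oxy]silane F7. Methylalumination as in step 7 gives [(E)-4-(tert-butyldimethylsilyloxy)-2,6-dimethylhept-1-en-1-yl]dimethylalumane F8, and coupling with 15 gives tert-butyl{[(3E)-4,8-dimethylnona-1,3-dien-6-yl]oxy}dimethylsilane F9. Hydrozirconation gives the alkylzirconocene chloride F10, which adds to 12 under the conditions of step 8 through the zirconium enolate F11 to give (3E,8S,11E)-14-[(tert-butyldimethylsilyl)oxy]-1-(furan-3-yl)-4,8,12,16-tetramethylheptadeca-3,11-dien-6-one F12; its silyloxy-bearing carbon is an inconsequential epimer mixture. Bu4NF/AcOH gives (3E,8S,11E)-1-(furan-3-yl)-14-hydroxy-4,8,12,16-tetramethylheptadeca-3,11-dien-6-one F13, and buffered Dess–Martin oxidation gives 23.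

Step 2. The SN2′ opening may be incompletely E-selective, so that a Z alcohol hard to separate would carry a C7=C8 geometric isomer through to the end, and some direct SN2 opening may compete. The fallback builds the alkene from a prenyl unit and oxidises it; it sets out from 3 and comes back at 6. Grignard reagent 5 (from 3 as in step 2) is coupled with 1-chloro-3-methylbut-2-ene under Li2CuCl4 catalysis in THF at 0 °C to give 3-(4-methylpent-3-en-1-yl)furan F14. Allylic oxidation with catalytic SeO2 and tBuOOH in CH2Cl2 at 0 °C, followed by NaBH4 to reduce any enal, should then hydroxylate the E-methyl group selectively and give 6.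

**Further compounds**
F1 | step 8 | {[(E)-5-bromo-2-methylpent-2-en-1-yl]oxy}(tert-butyl)dimethylsilane | BrCC/C=C(\C)CO[Si](C)(C)C(C)(C)C
F2 | step 8 | [(E)-5-(tert-butyldimethylsilyloxy)-4-methylpent-3-en-1-yl]magnesium bromide | Br[Mg]CC/C=C(\C)CO[Si](C)(C)C(C)(C)C
F3 | step 8 | S-ethyl (3S,6E)-8-[(tert-butyldimethylsilyl)oxy]-3,7-dimethyloct-6-enethioate | CCSC(=O)C[C@@H](C)CC/C=C(\C)CO[Si](C)(C)C(C)(C)C
F4 | step 8 | (3S,6E)-8-[(tert-butyldimethylsilyl)oxy]-3,7-dimethyloct-6-enal | O=CC[C@@H](C)CC/C=C(\C)CO[Si](C)(C)C(C)(C)C
F5 | step 8 | (3E,8S,11E)-13-[(tert-butyldimethylsilyl)oxy]-1-(furan-3-yl)-4,8,12-trimethyltrideca-3,11-dien-6-ol | CC(C)(C)[Si](C)(C)OC/C(C)=C/CC[C@H](C)CC(O)C/C(C)=C/CCc1ccoc1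
F6 | step 11 | 6-methylhept-1-yn-4-ol | C#CCC(O)CC(C)C
F7 | step 11 | tert-butyldimethyl[(6-methylhept-1-yn-4-yl)oxy]silane | C#CCC(O[Si](C)(C)C(C)(C)C)CC(C)C
F8 | step 11 | [(E)-4-(tert-butyldimethylsilyloxy)-2,6-dimethylhept-1-en-1-yl]dimethylalumane | C[Al](C)/C=C(\C)CC(O[Si](C)(C)C(C)(C)C)CC(C)C
F9 | step 11 | tert-butyl{[(3E)-4,8-dimethylnona-1,3-dien-6-yl]oxy}dimethylsilane | C=C/C=C(\C)CC(O[Si](C)(C)C(C)(C)C)CC(C)C
F10 | step 11 | chlorobis(cyclopentadienyl)[(E)-6-(tert-butyldimethylsilyloxy)-4,8-dimethylnon-3-en-1-yl]zirconium | CC(C)CC(O[Si](C)(C)C(C)(C)C)C/C(C)=C/CC[Zr](Cl)(C1C=CC=C1)C1C=CC=C1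
F11 | step 11 | chlorobis(cyclopentadienyl)zirconium enolate of F12 | CC(C)CC(O[Si](C)(C)C(C)(C)C)C/C(C)=C/CC[C@H](C)C=C(O[Zr](Cl)(C1C=CC=C1)C1C=CC=C1)C/C(C)=C/CCc1ccoc1
F12 | step 11 | (3E,8S,11E)-14-[(tert-butyldimethylsilyl)oxy]-1-(furan-3-yl)-4,8,12,16-tetramethylheptadeca-3,11-dien-6-one | CC(C)CC(O[Si](C)(C)C(C)(C)C)C/C(C)=C/CC[C@H](C)CC(=O)C/C(C)=C/CCc1ccoc1
F13 | step 11 | (3E,8S,11E)-1-(furan-3-yl)-14-hydroxy-4,8,12,16-tetramethylheptadeca-3,11-dien-6-one | CC(C)CC(O)C/C(C)=C/CC[C@H](C)CC(=O)C/C(C)=C/CCc1ccoc1
F14 | step 2 | 3-(4-methylpent-3-en-1-yl)furan | CC(C)=CCCc1ccoc1
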